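Everything rests on cutting C2–C3 together with the lactone bond O–C16. The enabling feature is that C3, the lactone carbinol carbon, sits beside fully substituted C4, so an aldehyde at C3 has no α-hydrogen, while C2 is the vinylogous γ-position of the C16 carbonyl across C15=C1. Removing a proton from the C2 methyl of a linear (E)-2,3-dimethyl enoate lets the dienolate attack the tethered C3 aldehyde; this closes the 14-membered carbocycle (C1–C14) and sets C3, and the C3 alkoxide then closes the δ-lactone (O–C3–C2–C1–C15–C16) at C16. The precursor is the open-chain C3–C16 aldehyde ester (4S,11S,12S,7E) with the 11,12-epoxide installed and O4 as a TBS ether.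

Key step: step 15

Remark: cembrane numbering is used throughout (ring C1–C14, C16 the lactone carbonyl, C17 on C15, C18 on C4, C19 on C8, C20 on C12), and the target re-derived from its SMILES is 1R,3R,4S,6E,8R,11S,12S,15S; (R)-2-methylglycidol of high ee is assumed purchasable (it is the D-(−)-tartrate Sharpless epoxide of 2-methylprop-2-en-1-ol); O4 carries TBS because a smaller silyl group would shift to the C3 alkoxide and block lactone closure (TES = triethylsilyl, TBS = tert-butyldimethylsilyl, PMB = 4-methoxybenzyl).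

Step 1
Reactants: 1 geranyl bromide
Product: 2 geranyl phenyl sulfone PhSO2–CH2–CH=C(Me)–(CH2)2–CH=CMe2 (2E)
Conditions: PhSO2Na, DMF, rt
Reagents that add atoms: sodium benzenesulfinate [Na+].[O-]S(=O)c1ccccc1
Why: SN2 S-alkylation of the sulfinate at the primary allylic bromide leaves the 2E alkene untouched.

Step 2
Reactants: 2 geranyl phenyl sulfone
Product: 3 (2E,6E)-2,6-dimethyl-8-(phenylsulfonyl)octa-2,6-dien-1-ol
Conditions: SeO2 (cat.), t-BuOOH, salicylic acid (cat.), CH2Cl2, 0 °C → rt
Reagents that add atoms: tert-butyl hydroperoxide CC(C)(C)OO (terminal oxidant); selenium dioxide O=[Se]=O (catalytic oxygen carrier)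
Why: Selenium dioxide allylic oxidation (ene reaction, then [2,3] shift) hydroxylates the E-methyl of the electron-rich terminal alkene, the other alkene being deactivated by the allylic sulfone; this carbon becomes C13.

Step 3
Reactants: 3 hydroxy sulfone
Product: 4 triethylsilyl ether PhSO2–CH2–CH=C(Me)–(CH2)2–CH=C(Me)–CH2OTES (2E,6E)
Conditions: TESCl, imidazole, CH2Cl2, 0 °C
Reagents that add atoms: chlorotriethylsilane CC[Si](Cl)(CC)CC
Why: Silylation masks the primary alcohol as a base-stable ether that can later be removed selectively beside a tertiary TBS ether.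

Step 4
Reactants: 5 (R)-2-methylglycidol
Product: 6 (S)-2-[(4-methoxybenzyloxy)methyl]-2-methyloxirane
Conditions: NaH, PMBCl, Bu4NI (cat.), THF/DMF, 0 °C → rt
Reagents that add atoms: 4-methoxybenzyl chloride COc1ccc(CCl)cc1
Why: Williamson etherification of the primary alkoxide does not involve the stereocentre (the Payne shift is degenerate and returns the same enantiomer); the descriptor changes from R to S only through CIP priorities.

Step 5
Reactants: 4 silyloxy sulfone; 6 PMB glycidyl ether
Product: 7 hydroxy sulfone PMBOCH2–C(Me)(OH)–CH2–CH(SO2Ph)–CH=C(Me)–(CH2)2–CH=C(Me)–CH2OTES (4S,7E,11E; both C6 epimers)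
Conditions: n-BuLi, THF–DMPU, −78 °C; then 6, −78 → 0 °C
Reagents that add atoms: none
Why: The α-sulfonyl allyl carbanion opens the 2,2-disubstituted epoxide at its unsubstituted carbon (SN2), forming C5–C6 and releasing the tertiary C4 alcohol with the configuration of 6 untouched (4S); the C6 epimers converge in step 7.

Step 6
Reactants: 7 hydroxy sulfone
Product: 8 silyl ether PMBOCH2–C(Me)(OTBS)–CH2–CH(SO2Ph)–CH=C(Me)–(CH2)2–CH=C(Me)–CH2OTES (4S,7E,11E; C6 epimers)
Conditions: TBSOTf, 2,6-lutidine, CH2Cl2, −78 → 0 °C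
Reagents that add atoms: tert-butyldimethylsilyl trifluoromethanesulfonate CC(C)(C)[Si](C)(C)OS(=O)(=O)C(F)(F)F
Why: Silyl triflate silylation is the standard way to cap a hindered tertiary alcohol; the primary TES and PMB ethers are inert.

Step 7
Reactants: 8 bis-silylated sulfone
Product: 10 allylic alcohol PMBOCH2–C(Me)(OTBS)–(CH2)2–CH=C(Me)–(CH2)2–CH=C(Me)–CH2OH (4S,7E,11E), via bis-silyl ether 9 (not isolated)
Conditions: Pd(dppp)Cl2 (cat.), LiBHEt3, THF, 0 °C; work-up; then PPTS (cat.), MeOH, 0 °C
Reagents that add atoms: none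
Why: Palladium-catalysed hydride displacement of the allylic sulfone delivers hydride to the less substituted C6 terminus of the π-allyl, so the 7E trisubstituted alkene stays in place; mild methanolysis then removes only the primary allylic TES ether.

Step 8
Reactants: 10 allylic alcohol
Product: 11 epoxy alcohol PMBOCH2–C(Me)(OTBS)–(CH2)2–CH=C(Me)–(CH2)2–CH(O)C(Me)–CH2OH with the 11,12-epoxide (4S,7E,11S,12S)
Conditions: Ti(Oi-Pr)4, L-(+)-diethyl tartrate, t-BuOOH, 4 Å MS, CH2Cl2, −20 °C
Reagents that add atoms: tert-butyl hydroperoxide CC(C)(C)OO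
Why: Sharpless asymmetric epoxidation oxidises only the alkene of the allylic alcohol (C11=C12; the 7,8-alkene has no directing hydroxyl), and L-(+)-tartrate delivers oxygen to the face that gives 11S,12S for this (E)-2-methyl-2-alkenol.

Step 9
Reactants: 11 epoxy alcohol
Product: 12 epoxy triflate (as 11 but C13H2–OSO2CF3; 4S,7E,11S,12S)
Conditions: Tf2O, 2,6-lutidine, CH2Cl2, −78 °C; used at once
Reagents that add atoms: trifluoromethanesulfonic anhydride FC(F)(F)S(=O)(=O)OS(=O)(=O)C(F)(F)F
Why: Sulfonylation gives a leaving group reactive enough for SN2 at the CH2 next to the fully substituted epoxide carbon at low temperature.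

Step 10
Reactants: 12 epoxy triflate; 13 ethyl 2-methylacetoacetate
Product: 14 β-keto ester PMBOCH2–C(Me)(OTBS)–(CH2)2–CH=C(Me)–(CH2)2–CH(O)C(Me)–CH2–CH2–CO–CH(Me)–CO2Et (4S,7E,11S,12S; C15 epimers)
Conditions: 13, NaH then n-BuLi, THF, 0 °C; then 12, −78 → −20 °C
Reagents that add atoms: none
Why: Huckin–Weiler dianion alkylation: the terminal (γ) carbanion of the acetoacetate dianion, the future C14, displaces the triflate and forms C13–C14; the C15 centre is erased on enolisation in step 11.

Step 11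
Reactants: 14 β-keto ester
Product: 15 (Z)-enol triflate …CH2–CH2–C(OTf)=C(Me)–CO2Et (OTf cis to CO2Et; 4S,7E,11S,12S)
Conditions: LiHMDS, THF, −78 °C; PhNTf2, −78 °C → rt
Reagents that add atoms: N-phenylbis(trifluoromethanesulfonimide) FC(F)(F)S(=O)(=O)N(c1ccccc1)S(=O)(=O)C(F)(F)F
Why: The lithium enolate of a β-keto ester is a chelate with the enolate oxygen cis to the ester carbonyl, so O-sulfonylation fixes the Z enol triflate.

Step 12
Reactants: 15 enol triflate
Product: 16 (E)-2,3-dimethyl enoate PMBOCH2–C(Me)(OTBS)–(CH2)2–CH=C(Me)–(CH2)2–CH(O)C(Me)–(CH2)2–C(Me)=C(Me)–CO2Et (4S,7E,11S,12S; C2 methyl cis to CO2Et)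
Conditions: Me2Zn, Pd(PPh3)4 (cat.), THF, 0 °C → rt
Reagents that add atoms: dimethylzinc C[Zn]C
Why: Negishi coupling at the vinyl triflate proceeds with retention, so the new C2 methyl ends up cis to the ester; ester, epoxide and silyl ether tolerate the organozinc.

Step 13
Reactants: 16 PMB ether
Product: 17 primary alcohol HOCH2–C(Me)(OTBS)–… (otherwise as 16; 4S,7E,11S,12S)
Conditions: DDQ, CH2Cl2/pH 7 buffer, 0 °C
Reagents that add atoms: none
Why: Oxidative cleavage of the PMB ether under buffered, neutral conditions spares the epoxide, the silyl ether and both alkenes.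

Step 14
Reactants: 17 primary alcohol
Product: 18 seco aldehyde OHC–C(Me)(OTBS)–(CH2)2–CH=C(Me)–(CH2)2–CH(O)C(Me)–(CH2)2–C(Me)=C(Me)–CO2Et (4S,7E,11S,12S; E-enoate)
Conditions: Dess–Martin periodinane, NaHCO3, CH2Cl2, 0 °C → rt
Reagents that add atoms: none
Why: Dess–Martin oxidation under buffered conditions gives the aldehyde, which cannot epimerise because C4 carries no hydrogen.

Step 15
Reactants: 18 seco aldehyde
Product: 21 (3R,4S,7E,11S,12S)-4-(tert-butyldimethylsilyloxy)-11,12-epoxycembra-1(15),7-dien-16,3-olide, via lithium dienolate 19 (not isolated), via lithium aldolate 20 (not isolated)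
Conditions: LTMP (from TMP, n-BuLi), THF, −78 °C, slow addition of 18 (final 1 mM); then DMPU, −78 → 0 °C; aq. NH4Cl
Reagents that add atoms: none
Why: Proposed new method: lithium tetramethylpiperidide, held at the ester carbonyl by lithium coordination, abstracts a proton from the C2 methyl (the only γ-position cis to C16 in the E-enoate) to give dienolate 19, whose terminal carbon C2 adds to the C3 aldehyde to give aldolate 20, and the C3 alkoxide of 20 then expels ethoxide from C16; the closest known reaction type is the intermolecular vinylogous aldol–lactonization of lithium dienolates of 2,3-dimethylbut-2-enoates with α-branched aldehydes, which gives 3,4-dimethyl-5,6-dihydropyran-2-ones in one operation, here untested as a ring closure. The 14-membered ring closes by 14-exo-trig addition of C2 to the carbonyl carbon C3 and the δ-lactone by 6-exo-trig acyl substitution at C16, the latter being the irreversible exit that also drains any α-adduct formed reversibly at the fully substituted C15. C3 is controlled by the adjacent stereocentre C4 in a Felkin–Anh/Cornforth arrangement: the C4–OTBS bond lies anti to the incoming C2, which passes the C4 methyl and not the C5 methylene, and this gives the 3,4-anti (3R) carbinol. The step needs γ- over α-attack (secured by the tetrasubstituted C15 and by lactonization being possible only from the cis γ-adduct), C2 over C14 deprotonation (secured by the E geometry fixed in step 12), ring closure over oligomerisation (high dilution, slow addition) and an aldehyde that can neither enolise nor self-condense (C4 bears no hydrogen). The TBS group keeps O4 from chelating lithium and from shifting to the C3 alkoxide before the lactone closes, and the trisubstituted epoxide and the 7,8-alkene do not react with the amide base below 0 °C.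

Step 16
Reactants: 21 unsaturated macrocyclic lactone
Product: 23 (1R,3R,4S,7E,11S,12S,15S)-4-(tert-butyldimethylsilyloxy)-11,12-epoxycembr-7-en-16,3-olide, via 15-epi lactone 22 (not isolated)
Conditions: (IPr)CuCl (cat.), NaOt-Bu (cat.), (EtO)2MeSiH, t-BuOH, toluene, rt; then KOt-Bu (cat.), t-BuOH, rt
Reagents that add atoms: none
Why: Conjugate reduction with an N-heterocyclic-carbene copper hydride, a catalyst class that reduces tetrasubstituted enoates, should deliver hydride to C1 on the lactone face anti to the C3–C4 bond (the face not spanned by the macrocyclic bridge), which places C14 cis to C4 (1R); alkoxide equilibration then moves the C15 methyl trans to C14 (15S, all-equatorial lactone), while the isolated alkene, epoxide and silyl ether are inert.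

Step 17
Reactants: 23 silyl ether lactone
Product: 24 (1R,3R,4S,7E,11S,12S,15S)-11,12-epoxy-4-hydroxycembr-7-en-16,3-olide
Conditions: TBAF, THF, rt → 40 °C
Reagents that add atoms: none
Why: Fluoride cleaves the tertiary TBS ether without acid, so the trisubstituted epoxide and the lactone survive, and C15 already sits in its thermodynamic configuration.

Step 18
Reactants: 24 hydroxy lactone
Product: 25 (1R,3R,4S,6E,8R,11S,12S,15S)-11,12-epoxy-8-hydroperoxy-4-hydroxycembr-6-en-16,3-olide (target)
Conditions: O2, tetraphenylporphyrin (cat.), visible light, CH2Cl2, −20 °C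
Reagents that add atoms: dioxygen O=O
Why: Schenck ene reaction: singlet oxygen bonds to C8 and takes an allylic hydrogen from C6 on the more crowded (C6/C19) side of the only remaining alkene, moving it suprafacially to 6E; the C8 configuration rests on attack at the exposed outer face of the ring alkene, which is relied on to be the 8R-forming face (substrate control only).

Compound list
1 | geranyl bromide, (2E)-1-bromo-3,7-dimethylocta-2,6-diene | CC(C)=CCC/C(C)=C/CBr | starting material
2 | geranyl phenyl sulfone PhSO2–CH2–CH=C(Me)–(CH2)2–CH=CMe2 (2E) | CC(C)=CCC/C(C)=C/CS(=O)(=O)c1ccccc1 | intermediate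
3 | (2E,6E)-2,6-dimethyl-8-(phenylsulfonyl)octa-2,6-dien-1-ol | OC/C(C)=C/CC/C(C)=C/CS(=O)(=O)c1ccccc1 | intermediate
4 | triethylsilyl ether PhSO2–CH2–CH=C(Me)–(CH2)2–CH=C(Me)–CH2OTES (2E,6E) | CC[Si](CC)(CC)OC/C(C)=C/CC/C(C)=C/CS(=O)(=O)c1ccccc1 | intermediate
5 | (R)-2-methylglycidol, (R)-(2-methyloxiran-2-yl)methanol | OC[C@]1(C)CO1 | starting material
6 | (S)-2-[(4-methoxybenzyloxy)methyl]-2-methyloxirane | COc1ccc(COC[C@]2(C)CO2)cc1 | intermediate
7 | hydroxy sulfone PMBOCH2–C(Me)(OH)–CH2–CH(SO2Ph)–CH=C(Me)–(CH2)2–CH=C(Me)–CH2OTES (4S,7E,11E; both C6 epimers) | COc1ccc(COC[C@@](C)(O)CC(/C=C(\C)CC/C=C(\C)CO[Si](CC)(CC)CC)S(=O)(=O)c2ccccc2)cc1 | intermediate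
8 | silyl ether PMBOCH2–C(Me)(OTBS)–CH2–CH(SO2Ph)–CH=C(Me)–(CH2)2–CH=C(Me)–CH2OTES (4S,7E,11E; C6 epimers) | COc1ccc(COC[C@@](C)(O[Si](C)(C)C(C)(C)C)CC(/C=C(\C)CC/C=C(\C)CO[Si](CC)(CC)CC)S(=O)(=O)c2ccccc2)cc1 | intermediate
9 | bis-silyl ether PMBOCH2–C(Me)(OTBS)–(CH2)2–CH=C(Me)–(CH2)2–CH=C(Me)–CH2OTES (4S,7E,11E) | COc1ccc(COC[C@@](C)(O[Si](C)(C)C(C)(C)C)CC/C=C(\C)CC/C=C(\C)CO[Si](CC)(CC)CC)cc1 | intermediate (not isolated)
10 | allylic alcohol PMBOCH2–C(Me)(OTBS)–(CH2)2–CH=C(Me)–(CH2)2–CH=C(Me)–CH2OH (4S,7E,11E) | COc1ccc(COC[C@@](C)(O[Si](C)(C)C(C)(C)C)CC/C=C(\C)CC/C=C(\C)CO)cc1 | intermediate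
11 | epoxy alcohol, as 10 with the 11,12-epoxide (4S,7E,11S,12S) | COc1ccc(COC[C@@](C)(O[Si](C)(C)C(C)(C)C)CC/C=C(\C)CC[C@@H]2O[C@@]2(C)CO)cc1 | intermediate
12 | epoxy triflate, as 11 with C13H2–OSO2CF3 | COc1ccc(COC[C@@](C)(O[Si](C)(C)C(C)(C)C)CC/C=C(\C)CC[C@@H]2O[C@@]2(C)COS(=O)(=O)C(F)(F)F)cc1 | intermediate
13 | ethyl 2-methylacetoacetate (ethyl 2-methyl-3-oxobutanoate) | CCOC(=O)C(C)C(C)=O | starting material
14 | β-keto ester …CH(O)C(Me)–CH2–CH2–CO–CH(Me)–CO2Et (4S,7E,11S,12S; C15 epimers) | COc1ccc(COC[C@@](C)(O[Si](C)(C)C(C)(C)C)CC/C=C(\C)CC[C@@H]2O[C@@]2(C)CCC(=O)C(C)C(=O)OCC)cc1 | intermediate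
15 | (Z)-enol triflate …CH2–CH2–C(OTf)=C(Me)–CO2Et (4S,7E,11S,12S) | COc1ccc(COC[C@@](C)(O[Si](C)(C)C(C)(C)C)CC/C=C(\C)CC[C@@H]2O[C@@]2(C)CC/C(OS(=O)(=O)C(F)(F)F)=C(\C)C(=O)OCC)cc1 | intermediate
16 | (E)-2,3-dimethyl enoate with C3–OPMB and C4–OTBS (4S,7E,11S,12S) | COc1ccc(COC[C@@](C)(O[Si](C)(C)C(C)(C)C)CC/C=C(\C)CC[C@@H]2O[C@@]2(C)CC/C(C)=C(\C)C(=O)OCC)cc1 | intermediate
17 | primary alcohol HOCH2–C(Me)(OTBS)–…–C(Me)=C(Me)–CO2Et (4S,7E,11S,12S) | OC[C@@](C)(O[Si](C)(C)C(C)(C)C)CC/C=C(\C)CC[C@@H]1O[C@@]1(C)CC/C(C)=C(\C)C(=O)OCC | intermediate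
18 | seco aldehyde OHC–C(Me)(OTBS)–(CH2)2–CH=C(Me)–(CH2)2–CH(O)C(Me)–(CH2)2–C(Me)=C(Me)–CO2Et (4S,7E,11S,12S; E-enoate) | O=C[C@@](C)(O[Si](C)(C)C(C)(C)C)CC/C=C(\C)CC[C@@H]1O[C@@]1(C)CC/C(C)=C(\C)C(=O)OCC | intermediate (key-step precursor)
19 | lithium dienolate of 18 (C2 deprotonated) | O=C[C@@](C)(O[Si](C)(C)C(C)(C)C)CC/C=C(\C)CC[C@@H]1O[C@@]1(C)CCC(=C)C(C)=C([O-])OCC.[Li+] | intermediate (not isolated)
20 | lithium aldolate, 14-membered ring with C3–OLi and exocyclic ethyl enoate (3R,4S) | CCOC(=O)/C(C)=C1\C[C@@H]([O-])[C@@](C)(O[Si](C)(C)C(C)(C)C)CC/C=C(\C)CC[C@@H]2O[C@@]2(C)CC1.[Li+] | intermediate (not isolated)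
21 | (3R,4S,7E,11S,12S)-4-(tert-butyldimethylsilyloxy)-11,12-epoxycembra-1(15),7-dien-16,3-olide | CC1=C2CC[C@]3(C)O[C@H]3CC/C(C)=C/CC[C@](C)(O[Si](C)(C)C(C)(C)C)[C@@H](C2)OC1=O | intermediate (key-step product)
22 | 15-epi lactone, (1R,3R,4S,7E,11S,12S,15R) | C[C@H]1C(=O)O[C@@H]2C[C@H]1CC[C@]1(C)O[C@H]1CC/C(C)=C/CC[C@]2(C)O[Si](C)(C)C(C)(C)C | intermediate (not isolated)
23 | (1R,3R,4S,7E,11S,12S,15S)-4-(tert-butyldimethylsilyloxy)-11,12-epoxycembr-7-en-16,3-olide | C[C@@H]1C(=O)O[C@@H]2C[C@H]1CC[C@]1(C)O[C@H]1CC/C(C)=C/CC[C@]2(C)O[Si](C)(C)C(C)(C)C | intermediate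
24 | (1R,3R,4S,7E,11S,12S,15S)-11,12-epoxy-4-hydroxycembr-7-en-16,3-olide | C[C@@H]1C(=O)O[C@@H]2C[C@H]1CC[C@]1(C)O[C@H]1CC/C(C)=C/CC[C@]2(C)O | intermediate
25 | (1R,3R,4S,6E,8R,11S,12S,15S)-11,12-epoxy-8-hydroperoxy-4-hydroxycembr-6-en-16,3-olide | C[C@@H]1C(=O)O[C@@H]2C[C@H]1CC[C@]1(C)O[C@H]1CC[C@@](C)(OO)/C=C/C[C@]2(C)O | target

Total step count: 18. Longest linear sequence: 17 steps (1 → 25; step 4 is a one-step side branch).

Steps most likely to fail

1. Step 15 (proposed new method). Several processes can go wrong: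
- intermolecular aldol addition may out-run ring closure;
- facial selectivity at C3 may be poor, because the Felkin–Anh preference only distinguishes methyl from methylene on C4;
- the amide may deprotonate C14 instead of C2;
- the silyl group may shift from O4 to the C3 alkoxide before acyl transfer.

Fallback with known chemistry, leaving the route at 12 and rejoining at 21: the triflate 12 is alkylated with lithiated acetone N,N-dimethylhydrazone to give the hydrazone F1. Hydrolysis (Cu(OAc)2, THF/H2O) gives the methyl ketone F2. DDQ gives the primary alcohol F3, and Dess–Martin oxidation gives the keto aldehyde F4. An aldol macrocyclisation of the kinetic methyl-ketone enolate onto the non-enolisable aldehyde (KHMDS, THF, −78 °C, high dilution) gives the 14-membered β-hydroxy ketone F5, which fixes the C2–C3 bond and ring regiochemistry by the ketone rather than by a dienolate; C3 depends on the same C4-controlled addition. Steglich esterification of the C3 hydroxyl with 2-(diethoxyphosphoryl)propanoic acid (DCC, DMAP) gives the phosphonate ester F6. An intramolecular Horner–Wadsworth–Emmons reaction (LiCl, DBU, MeCN) then forms C1=C15 and closes the lactone to give 21.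

2. Step 18. Singlet oxygen may abstract hydrogen from the C19 methyl instead of C6 (loss of regiocontrol), or bond to the wrong face of C8 (loss of facial control), since both are governed only by the ring conformation.

Fallback, leaving at 23 and rejoining at 25: the order of the last two operations is inverted, so that the control element changes from a free, hydrogen-bonding 4-hydroxyl to a bulky silyl ether that shields the C4 side and alters the ring conformation. Photooxygenation of 23 (O2, tetraphenylporphyrin, light, CCl4 or benzene) gives the silyl-protected hydroperoxide F7, and buffered fluoride (TBAF/AcOH, THF) then gives 25.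

3. Step 16. Hydride transfer to the tetrasubstituted β-carbon C1 may stall, or may come from the face that gives the C1 epimer.

Fallback, leaving at 21 and rejoining at 23: hydride delivery is replaced by an electron-transfer conjugate reduction (SmI2, HMPA, t-BuOH, THF, 0 °C), in which C1 is set by protonation of the β-carbanion and not by a ligated metal hydride. The same alkoxide equilibration of C15 follows; no new isolated compound arises.

Further compounds
F1 | step 15 | hydrazone, as 12 with C13H2–CH2–C(Me)=N–NMe2 in place of C13H2–OTf (4S,7E,11S,12S) | COc1ccc(COC[C@@](C)(O[Si](C)(C)C(C)(C)C)CC/C=C(\C)CC[C@@H]2O[C@@]2(C)CCC(C)=NN(C)C)cc1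
F2 | step 15 | methyl ketone PMBOCH2–C(Me)(OTBS)–(CH2)2–CH=C(Me)–(CH2)2–CH(O)C(Me)–(CH2)2–CO–CH3 (4S,7E,11S,12S) | COc1ccc(COC[C@@](C)(O[Si](C)(C)C(C)(C)C)CC/C=C(\C)CC[C@@H]2O[C@@]2(C)CCC(C)=O)cc1
F3 | step 15 | primary alcohol of F2 (PMB removed) | OC[C@@](C)(O[Si](C)(C)C(C)(C)C)CC/C=C(\C)CC[C@@H]1O[C@@]1(C)CCC(C)=O
F4 | step 15 | keto aldehyde OHC–C(Me)(OTBS)–…–(CH2)2–CO–CH3 (4S,7E,11S,12S) | O=C[C@@](C)(O[Si](C)(C)C(C)(C)C)CC/C=C(\C)CC[C@@H]1O[C@@]1(C)CCC(C)=O
F5 | step 15 | 14-membered β-hydroxy ketone, C1 ketone and C3 carbinol (3R,4S,7E,11S,12S) | O[C@@H]1CC(=O)CC[C@]2(C)O[C@H]2CC/C(C)=C/CC[C@]1(C)O[Si](C)(C)C(C)(C)C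
F6 | step 15 | C3 ester of F5 with 2-(diethoxyphosphoryl)propanoic acid | CCOP(=O)(OCC)C(C)C(=O)O[C@@H]1CC(=O)CC[C@]2(C)O[C@H]2CC/C(C)=C/CC[C@]1(C)O[Si](C)(C)C(C)(C)C
F7 | step 18 | 4-O-TBS ether of the target hydroperoxide (1R,3R,4S,6E,8R,11S,12S,15S) | C[C@@H]1C(=O)O[C@@H]2C[C@H]1CC[C@]1(C)O[C@H]1CC[C@@](C)(OO)/C=C/C[C@]2(C)O[Si](C)(C)C(C)(C)C
F0 | step 16 | none | none
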